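The target is (1R,2S,4S,5R)-1,4-dibromo-5-chloro-2-[(E)-2-chloroethenyl]-1,5-dimethylcyclohexane, and the 7-oxabicyclo[2.2.1]heptane intermediates carry the same carbon numbers.
Enabling feature: the bromine-bearing carbons C1 and C4 lie para across the ring and are joined on one side by C6H2–C5(Cl)(CH3). One oxygen in place of both bromines gives the five-membered ring O7–C1–C6–C5–C4, a reduced 2,4-dimethylfuran bridged over the carbocycle.
Retrosynthetic cuts, in order: C4–Br (to C4–OH, inversion), C1–Br (to the O7 bridge), the side-chain C=C (to CHO), C5–Cl and C6–H (to C5=C6), then C1–C2 and C3–C4 together by retro-[4+2] to 2,4-dimethylfuran and an acryloyl imide.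
Forward: the furan ring is bought, the six-membered ring closes in step 1, the bicycle serves as a rigid template through step 6, and the oxygen ring is opened in step 7 to leave the monocycle.
Stereochemistry: a chiral copper Lewis acid fixes the absolute sense and, with the endo rule, C2. C5 comes from anti addition of PhSeCl (selenium exo, chloride endo), C1 from upper-face bromide capture as the bridge opens (retention), and C4 from SN2 inversion of the freed alcohol.
Key step: step 1

Assumption: 2,4-dimethylfuran and 3-acryloyl-1,3-oxazolidin-2-one are taken as catalogue chemicals, and the configuration is taken exactly as in the given SMILES, with C4–Br and C5–Cl cis.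

Step 1
Reactants: 1 2,4-dimethylfuran; 2 3-acryloyl-1,3-oxazolidin-2-one
Product: 3 3-[(1R,2R,4R)-1,5-dimethyl-7-oxabicyclo[2.2.1]hept-5-ene-2-carbonyl]-1,3-oxazolidin-2-one (acyl group endo)
Conditions: Cu(SbF6)2/(R,R)-t-Bu-box (10 mol %; from CuCl2, AgSbF6 and 2,2'-(propane-2,2-diyl)bis[(4R)-4-tert-butyl-4,5-dihydro-1,3-oxazole]), 1 (2 equiv), CH2Cl2, -78 °C; cold filtration through silica gel
Reagents that add atoms: none
Why: Imide 2 binds through both carbonyl oxygens to divalent copper in a square-planar s-cis chelate, which lowers its LUMO, and the furan adds in a concerted but asynchronous suprafacial–suprafacial [4π+2π] cycloaddition in which the C3–C4 bond (acrylate CH2 to the free furan α-carbon) runs ahead of the C1–C2 bond. The closest known reaction type is the bis(oxazoline)–copper catalysed Diels–Alder reaction of furan with this same dienophile. The cyclohexene ring C1–C6 closes by intermolecular [4+2] cycloaddition, and the same event turns the furan into the 2,5-dihydrofuran ring O7–C1–C6–C5–C4, so that O7 ends as a one-atom bridge over the new ring. C1 and C4 are necessarily cis-bridged because both bonds form on one face of the planar furan, C2 is set endo by the kinetic endo preference of the chelated dienophile at -78 °C, and the absolute sense comes from the tert-butyl groups of the ligand: in the chelate model the (S,S)-ligand leaves the Cα Re face open (2S series), so the (R,R)-ligand exposes the Si face needed for 2R. The step needs the carbonyl-bearing carbon next to the methylated bridgehead, and both methyl groups secure this, because the 2-methyl ("ortho" rule) and the 4-methyl ("para" rule) both enlarge the HOMO coefficient at the unsubstituted C5 of the furan, which therefore bonds to the acrylate β-carbon. It also needs cycloaddition to outrun conjugate alkylation at that carbon and cycloreversion, which the low temperature, the cold removal of the catalyst and the immediate use of 3 in step 2 are meant to secure.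

Step 2
Reactants: 3 3-[(1R,2R,4R)-1,5-dimethyl-7-oxabicyclo[2.2.1]hept-5-ene-2-carbonyl]-1,3-oxazolidin-2-one
Product: 4 3-[(1S,2R,4R,5S,6S)-5-chloro-1,5-dimethyl-6-(phenylselanyl)-7-oxabicyclo[2.2.1]heptane-2-carbonyl]-1,3-oxazolidin-2-one (Cl endo, 5-CH3 exo, SePh exo, acyl endo)
Conditions: PhSeCl (1.05 equiv), CH2Cl2, -78 °C to rt
Reagents that add atoms: benzeneselenenyl chloride, Cl[Se]c1ccccc1
Why: Electrophilic anti 1,2-addition (selenochlorination) to the strained C5=C6 bond: selenium attacks the open exo face to give the seleniranium ion and chloride opens it from the endo face at the tertiary, more cationic C5 (Markovnikov sense; the endo imide can reach only C6), which sets C5 with Cl endo and CH3 exo, trans to the O7–C4 bond, and removes the alkene that would allow cycloreversion.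

Step 3
Reactants: 4 3-[(1S,2R,4R,5S,6S)-5-chloro-1,5-dimethyl-6-(phenylselanyl)-7-oxabicyclo[2.2.1]heptane-2-carbonyl]-1,3-oxazolidin-2-one
Product: 5 3-[(1R,2R,4R,5R)-5-chloro-1,5-dimethyl-7-oxabicyclo[2.2.1]heptane-2-carbonyl]-1,3-oxazolidin-2-one
Conditions: Bu3SnH (1.1 equiv), Et3B (0.2 equiv), air, toluene, 0 °C to rt
Reagents that add atoms: none
Why: Radical-chain reductive deselenation with a tin hydride: phenylselanyl transfer to tin is far faster than abstraction of the tertiary chlorine, and the C6 radical takes hydrogen before it could lose the β-chlorine (which would rebuild a strained bicyclic alkene), so steps 2 and 3 together amount to a Markovnikov addition of HCl with chloride on the endo face; no stereocentre forms at C6.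

Step 4
Reactants: 5 3-[(1R,2R,4R,5R)-5-chloro-1,5-dimethyl-7-oxabicyclo[2.2.1]heptane-2-carbonyl]-1,3-oxazolidin-2-one
Product: 6 [(1R,2S,4R,5R)-5-chloro-1,5-dimethyl-7-oxabicyclo[2.2.1]heptan-2-yl]methanol
Conditions: LiBH4, H2O (1 equiv), Et2O, 0 °C
Reagents that add atoms: none
Why: Reductive cleavage of an N-acyloxazolidinone with LiBH4 to the primary alcohol, which leaves the tertiary chloride, the ether bridge and the C2 stereocentre untouched.

Step 5
Reactants: 6 [(1R,2S,4R,5R)-5-chloro-1,5-dimethyl-7-oxabicyclo[2.2.1]heptan-2-yl]methanol
Product: 7 (1R,2R,4R,5R)-5-chloro-1,5-dimethyl-7-oxabicyclo[2.2.1]heptane-2-carbaldehyde (CHO endo)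
Conditions: Dess–Martin periodinane, CH2Cl2, 0 °C to rt
Reagents that add atoms: none
Why: Dess–Martin oxidation under non-basic conditions, chosen so that the endo aldehyde neither epimerises at C2 nor expels the β-oxygen O7; with C5–C6 saturated, cycloreversion is no longer possible.

Step 6
Reactants: 7 (1R,2R,4R,5R)-5-chloro-1,5-dimethyl-7-oxabicyclo[2.2.1]heptane-2-carbaldehyde
Product: 8 (1R,2S,4R,5R)-5-chloro-2-[(E)-2-chloroethenyl]-1,5-dimethyl-7-oxabicyclo[2.2.1]heptane
Conditions: CrCl2 (6 equiv), CHCl3 (2 equiv), THF, 65 °C
Reagents that add atoms: chloroform, ClC(Cl)Cl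
Why: Takai olefination: the gem-dichromium reagent formed from CHCl3 and divalent chromium adds to the aldehyde and eliminates to the (E)-chloroalkene under steric control, the unactivated tertiary alkyl chloride is not reduced by CrCl2 in THF, and the step is placed before any C–Br bond exists because alkyl bromides and vicinal dihalides would not survive divalent chromium.

Step 7
Reactants: 8 (1R,2S,4R,5R)-5-chloro-2-[(E)-2-chloroethenyl]-1,5-dimethyl-7-oxabicyclo[2.2.1]heptane
Product: 10 (1R,2R,4R,5S)-4-bromo-2-chloro-5-[(E)-2-chloroethenyl]-2,4-dimethylcyclohexan-1-ol (carbinol carbon = C4 of the target), via dibromoboryl ether 9 (not isolated)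
Conditions: BBr3 (1.1 equiv), CH2Cl2, -78 °C; then H2O
Reagents that add atoms: boron tribromide, BrB(Br)Br
Why: Lewis-acid ether cleavage with BBr3: boron binds O7 and the strained bridge ionises at the tertiary C1 rather than at C4 (secondary, flanked by the quaternary C5 and deactivated by its chlorine), and as C1 drops into the chair with the side chain equatorial the syn-axial C5–Cl screens the lower face, so bromide passed on from the bromoborate still held on the upper face at O–C4 enters equatorially and C1–Br forms with retention, trans to the C2 side chain.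

Step 8
Reactants: 10 (1R,2R,4R,5S)-4-bromo-2-chloro-5-[(E)-2-chloroethenyl]-2,4-dimethylcyclohexan-1-ol
Product: 11 (1R,2S,4S,5R)-1,4-dibromo-5-chloro-2-[(E)-2-chloroethenyl]-1,5-dimethylcyclohexane
Conditions: PPh3, CBr4, CH2Cl2, 0 °C to 40 °C
Reagents that add atoms: carbon tetrabromide, BrC(Br)(Br)Br
Why: Appel reaction: the axial C4–OH is activated on phosphorus and displaced by bromide in an SN2 step with inversion, the same invertive displacement next to an anti C–Cl bond that turns trans-2-chlorocyclohexanol derivatives into cis-1,2-dihalides, which places C4–Br equatorial and cis to C5–Cl, while the neutral medium avoids epoxide closure of the chlorohydrin and spares the tertiary halides.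

Compound list
1 | 2,4-dimethylfuran | Cc1cc(C)co1 | starting material
2 | 3-acryloyl-1,3-oxazolidin-2-one | C=CC(=O)N1CCOC1=O | starting material
3 | 3-[(1R,2R,4R)-1,5-dimethyl-7-oxabicyclo[2.2.1]hept-5-ene-2-carbonyl]-1,3-oxazolidin-2-one | CC1=C[C@@]2(C)O[C@@H]1C[C@H]2C(=O)N1CCOC1=O | intermediate
4 | 3-[(1S,2R,4R,5S,6S)-5-chloro-1,5-dimethyl-6-(phenylselanyl)-7-oxabicyclo[2.2.1]heptane-2-carbonyl]-1,3-oxazolidin-2-one | C[C@@]1(Cl)[C@@H]([Se]c3ccccc3)[C@@]2(C)O[C@@H]1C[C@H]2C(=O)N1CCOC1=O | intermediate
5 | 3-[(1R,2R,4R,5R)-5-chloro-1,5-dimethyl-7-oxabicyclo[2.2.1]heptane-2-carbonyl]-1,3-oxazolidin-2-one | C[C@@]1(Cl)C[C@@]2(C)O[C@@H]1C[C@H]2C(=O)N1CCOC1=O | intermediate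
6 | [(1R,2S,4R,5R)-5-chloro-1,5-dimethyl-7-oxabicyclo[2.2.1]heptan-2-yl]methanol | C[C@@]1(Cl)C[C@@]2(C)O[C@@H]1C[C@H]2CO | intermediate
7 | (1R,2R,4R,5R)-5-chloro-1,5-dimethyl-7-oxabicyclo[2.2.1]heptane-2-carbaldehyde | C[C@@]1(Cl)C[C@@]2(C)O[C@@H]1C[C@H]2C=O | intermediate
8 | (1R,2S,4R,5R)-5-chloro-2-[(E)-2-chloroethenyl]-1,5-dimethyl-7-oxabicyclo[2.2.1]heptane | C[C@@]1(Cl)C[C@@]2(C)O[C@@H]1C[C@H]2/C=C/Cl | intermediate
9 | dibromo{[(1R,2R,4R,5S)-4-bromo-2-chloro-5-[(E)-2-chloroethenyl]-2,4-dimethylcyclohexyl]oxy}borane | C[C@@]1(Cl)C[C@@](C)(Br)[C@H](/C=C/Cl)C[C@H]1OB(Br)Br | intermediate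
10 | (1R,2R,4R,5S)-4-bromo-2-chloro-5-[(E)-2-chloroethenyl]-2,4-dimethylcyclohexan-1-ol | C[C@@]1(Cl)C[C@@](C)(Br)[C@H](/C=C/Cl)C[C@H]1O | intermediate
11 | (1R,2S,4S,5R)-1,4-dibromo-5-chloro-2-[(E)-2-chloroethenyl]-1,5-dimethylcyclohexane | C[C@@]1(Cl)C[C@@](C)(Br)[C@H](/C=C/Cl)C[C@@H]1Br | target

Total step count: 8. Longest linear sequence: 8 steps (1 and 2 to 11).

Steps most likely to fail

**Step 7 (bridge opening).** The C1 cation may lose a proton or take a 1,2-hydride shift from C2. Bromide may be captured from the lower face, and chloride–bromide exchange may occur at C5.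

The fallback replaces the cationic C1–Br bond formation with a radical one. It sets out from 8 and comes back at 10.
- Eliminative ether opening with TMSOTf and 2,6-lutidine (CH2Cl2, -78 to 0 °C), the silyl triflate/amine method known for epoxides, should let the hindered base take a proton from the exposed C1 methyl group. This gives the exocyclic-alkene silyl ether F1.
- Acid methanolysis (pyridinium p-toluenesulfonate, MeOH) frees the alkenol F2. No base is used, because the trans-diaxial chlorohydrin would undergo ring closure.
- Markovnikov hydrogen-atom-transfer hydrobromination (Co(acac)2, t-BuOOH, Et3SiH, TsBr, n-PrOH, rt) makes the tertiary C1 radical. Its lower face is blocked by the syn-axial C5–Cl, so bromine transfer from above should give 10.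

**Step 8 (bromide displacement at C4).** Displacement may be slow at a secondary carbon next to a quaternary one. Other risks are anti elimination toward C3, chlorine participation leading to retention or halogen migration, and ionisation of the tertiary bromide during a long reaction.

The fallback changes the order of events, so that C4 is brominated while C1 is still an alkene carbon and no tertiary bromide is present. It sets out from 8 and comes back at 11.
- 8 is taken to the alkenol F2 as described for step 7.
- F2 is converted (Tf2O, pyridine, CH2Cl2, -20 °C) into the alkenyl triflate F3.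
- The triflate allows a separate displacement in a non-ionising medium (Bu4NBr, toluene, rt to 60 °C) to give the inverted alkenyl bromide F4.
- The same hydrogen-atom-transfer hydrobromination then sets C1 last and gives 11.

**Step 1 (cycloaddition).** The free furan α-position may undergo conjugate, Friedel–Crafts-type alkylation under Lewis acid. Cycloreversion may set in on warming, and the bridgehead methyl group may erode endo and facial selectivity.

The fallback gives up Lewis-acid catalysis and asymmetric induction. It sets out from 1 and 2 and comes back at 3.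
- 1 and 2 are combined without catalyst at 10–15 kbar (CH2Cl2, rt).
- The racemic endo adduct is resolved by chromatography on a chiral stationary phase.
- 3 goes on to step 2 and the mirror-image adduct F5 is set aside.

Further compounds
F1 | step 7 | {[(1R,2R,5S)-2-chloro-5-[(E)-2-chloroethenyl]-2-methyl-4-methylidenecyclohexyl]oxy}trimethylsilane | C[C@@]1(Cl)CC(=C)[C@H](/C=C/Cl)C[C@H]1O[Si](C)(C)C
F2 | step 7 | (1R,2R,5S)-2-chloro-5-[(E)-2-chloroethenyl]-2-methyl-4-methylidenecyclohexan-1-ol | C[C@@]1(Cl)CC(=C)[C@H](/C=C/Cl)C[C@H]1O
F3 | step 8 | (1R,2R,5S)-2-chloro-5-[(E)-2-chloroethenyl]-2-methyl-4-methylidenecyclohexyl trifluoromethanesulfonate | C[C@@]1(Cl)CC(=C)[C@H](/C=C/Cl)C[C@H]1OS(=O)(=O)C(F)(F)F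
F4 | step 8 | (1R,2S,4S)-2-bromo-1-chloro-4-[(E)-2-chloroethenyl]-1-methyl-5-methylidenecyclohexane | C[C@@]1(Cl)CC(=C)[C@H](/C=C/Cl)C[C@@H]1Br
F5 | step 1 | 3-[(1S,2S,4S)-1,5-dimethyl-7-oxabicyclo[2.2.1]hept-5-ene-2-carbonyl]-1,3-oxazolidin-2-one | CC1=C[C@]2(C)O[C@H]1C[C@@H]2C(=O)N1CCOC1=O
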